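The over-reaction product cannot be read off the zeta run, since its last reading of 0.6% is smaller than the scatter of 1 percentage point. So I take what can be read.

| setting | zeta | north | west |
|---|---|---|---|
| starting material | 0.18 M | 0.092 M | 0.092 M |
| partner | 0.166 M | 0.166 M | 0.166 M |
| second reagent | 0.11 M | 0.110 M | 0.110 M |
| remark | run made earlier |  |  |
| time |  | 120 min | 50 min |

zeta run (percent of the starting material charged)

| time / min | starting material / % | intermediate / % | target / % | over-reaction product / % |
|---|---|---|---|---|
| 1.33 | 95.3 | 2.7 | 0.8 | 1.1 |
| 2.00 | 94.3 | 6.1 | 0.9 | 0.1 |
| 3.00 | 92.2 | 7.4 | 1.0 | 0.3 |
| 4.00 | 91.3 | 9.8 | 0.7 | 0 |
| 6.00 | 85.1 | 14.0 | 0.7 | 0 |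
| 10.0 | 80.1 | 19.2 | 2.1 | 0.7 |
| 15.0 | 70.3 | 22.7 | 4.6 | 0.6 |

(scatter of a reading: 1 percentage point)



1. which of these there is most of at the end, counted by the starting material in it, north (target / over-reaction product / intermediate / starting material)
2. which of these there is most of at the end, counted by the starting material in it, west (target / over-reaction product / intermediate / starting material)
3. final amount of the leader among these, as a percentage of the starting material charged, in north
4. final amount of the leader among these, as a percentage of the starting material charged, in west

In the zeta run, starting material falls to 70.3% at 15.0 min. Partner is the limiting reagent of that run, at 0.166 M against 0.18 M of starting material, so I cannot hold it at its charge. I let it fall mole for mole with starting material, a second-order reckoning, and from that one reading I get a constant of 0.173 M⁻¹ min⁻¹.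

The count of turnovers is the natural logarithm of starting material charged over starting material left, reckoned with that constant and with partner falling in the same way, and for west it comes to 1.10. The part of starting material left is one over the exponential of the count. Below a count of 0.693, more than half is still starting material, so it must lead.

But west stands above that mark, and its count leaves 33.3%, against the forecast's 35%. The count does not say how the rest divides between intermediate and target, so I name no leader for west from it. North's count of 2.21 leaves 11.0%.

The forecast says target at 57% for north and intermediate at 37% for west, and warns that over-reaction “could take some target by 120 min”.

    partner + target → over-reaction product (k = 0.0340 M⁻¹ min⁻¹)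
    second reagent + intermediate → target (k = 0.158 M⁻¹ min⁻¹)
    starting material + partner → intermediate (k = 0.167 M⁻¹ min⁻¹)

West gives intermediate at 41.5% with 34.4% starting material, where its count left 33.3%. North gives target at 45.5%, with 9.24% over-reaction product. The neighbour is west read at 12 min: its count is 0.316, under the mark, and leaves 72.9%, so starting material must lead. That flask shows starting material in the lead, at 73.6%.

The numbers in the tables come from a simulation on assumed constants, and the scatter is random.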